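**Plan**

- Retrosynthesis: after removing the silyl groups and a carboxyl carried on the resorcinol ring, the ring C–C bond between the styryl-bearing carbon and the carboxyl-bearing carbon is cut. This unfolds the 3,5-dihydroxyphenyl ring into a 9-aryl-3,5,7-trioxonon-8-enoate.
- The chain is cut at C6–C7 (3,5-dioxohexanoate trianion plus a cinnamoyl N-methoxy-N-methylamide) and at the aryl–vinyl bond (Heck). The dihydrofuran ring is cut at C2–C3 (carbenoid C–H insertion), the diazo ester at its aryl–C bond, and the benzyl ether at O–CH2.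
- Forward: benzyl aryl ether → aryldiazoacetate → dihydrobenzofuran (five-membered ring, closed first) → trans ester → alcohol → silyl ether → Heck → polyketone chain → resorcinol ring (six-membered, closed last) → decarboxylation → desilylation.
- Stereochemistry: C2 (R) comes from the chiral dirhodium carboxylate in the C–H insertion. C3 (S) comes from base epimerisation of the cis ester to trans under control of C2. The E alkene comes from the Heck reaction.
- Enabling feature: a benzene ring with oxygens at its 3- and 5-positions, joined at C1 to a trans CH=CH–aryl unit. Its six ring carbons map onto C2–C7 of a poly-β-carbonyl chain: C3 and C5 carbonyls become the phenols, C7 carries the vinyl group, and C2 carries a removable carboxyl.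

Key step: step 13

Assumption: Rh2(S-PTTL)4 is taken to deliver the 2R insertion product, and the ethyl ester is taken to behave like the methyl esters usual for this catalyst class; if the sense were opposite, Rh2(R-PTTL)4 would be used in step 6.

Shorthand in names: TIPS = triisopropylsilyl; TBS = tert-butyldimethylsilyl; Ar = 3-methoxy-4-(TIPS-oxy)phenyl; DHB = (2R,3S)-3-(TBS-oxymethyl)-7-methoxy-2-Ar-2,3-dihydro-1-benzofuran-5-yl (2-aryl and 3-CH2O trans).

**Route**

Step 1
Reactants: 1 vanillin (4-hydroxy-3-methoxybenzaldehyde)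
Product: 2 3-methoxy-4-(TIPS-oxy)benzaldehyde
Conditions: TIPSCl, imidazole, DMF, rt
Reagents that add atoms: triisopropylsilyl chloride, CC(C)[Si](Cl)(C(C)C)C(C)C
Why: Imidazole-mediated O-silylation of the phenol gives a bulky aryl silyl ether that should tolerate the hydride, carbenoid, palladium and amide-base steps ahead and fall to fluoride at the end.

Step 2
Reactants: 2 3-methoxy-4-(TIPS-oxy)benzaldehyde
Product: 3 [3-methoxy-4-(TIPS-oxy)phenyl]methanol
Conditions: NaBH4, THF–MeOH, 0 °C
Reagents that add atoms: none
Why: Borohydride reduction of the aryl aldehyde to the benzylic alcohol is chemoselective and leaves the aryl silyl ether intact at 0 °C.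

Step 3
Reactants: 4 4-bromo-2-methoxyphenol
Product: 5 4-bromo-2-iodo-6-methoxyphenol
Conditions: N-iodosuccinimide, TsOH (cat.), MeCN, 0 °C to rt
Reagents that add atoms: N-iodosuccinimide, O=C1CCC(=O)N1I
Why: Electrophilic aromatic iodination is directed by the free hydroxyl to its only open ortho position (para is blocked by bromine), installing a C–I bond that can be addressed selectively beside C–Br.

Step 4
Reactants: 5 4-bromo-2-iodo-6-methoxyphenol; 3 [3-methoxy-4-(TIPS-oxy)phenyl]methanol
Product: 6 5-bromo-1-iodo-3-methoxy-2-(Ar-methoxy)benzene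
Conditions: PPh3, DIAD, THF, 0 °C to rt
Reagents that add atoms: none
Why: Mitsunobu etherification lets the acidic phenol displace the benzylic oxyphosphonium under neutral conditions, avoiding the labile 4-silyloxybenzyl halide and basic carbonate that could shift the aryl silyl group.

Step 5
Reactants: 6 5-bromo-1-iodo-3-methoxy-2-(Ar-methoxy)benzene; 7 ethyl diazoacetate
Product: 8 ethyl 2-[5-bromo-3-methoxy-2-(Ar-methoxy)phenyl]-2-diazoacetate
Conditions: Pd(PPh3)4 (5 mol%), PPh3 (10 mol%), Ag2CO3 (0.5 equiv), Et3N, toluene, rt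
Reagents that add atoms: none
Why: Palladium-catalysed cross-coupling of an aryl iodide with the C–H bond of a diazoacetate retains the diazo group, and at room temperature oxidative addition of zerovalent palladium occurs at C–I only, keeping C–Br for step 10.

Step 6
Reactants: 8 ethyl 2-[5-bromo-3-methoxy-2-(Ar-methoxy)phenyl]-2-diazoacetate
Product: 9 ethyl (2R,3S)-5-bromo-7-methoxy-2-Ar-2,3-dihydro-1-benzofuran-3-carboxylate (2,3-cis)
Conditions: Rh2(S-PTTL)4, dirhodium tetrakis[N-phthaloyl-(S)-tert-leucinate] (1 mol%), toluene, −60 °C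
Reagents that add atoms: none
Why: Intramolecular 1,5 C–H insertion of the dirhodium donor/acceptor carbenoid into the ether-activated benzylic C–H bond closes the dihydrofuran ring; the chiral tert-leucinate ligands select one of the two enantiotopic benzylic hydrogens and so set C2 as R, and the compact three-centre transition state is expected to place aryl and ester cis (C3 S at this stage).

Step 7
Reactants: 9 ethyl (2R,3S)-5-bromo-7-methoxy-2-Ar-2,3-dihydro-1-benzofuran-3-carboxylate (2,3-cis)
Product: 10 ethyl (2R,3R)-5-bromo-7-methoxy-2-Ar-2,3-dihydro-1-benzofuran-3-carboxylate (2,3-trans)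
Conditions: NaOEt (0.3 equiv), EtOH–THF, 0 °C to rt
Reagents that add atoms: none
Why: Base epimerisation by enolisation and reprotonation at the ester-bearing benzylic C3 gives the thermodynamically preferred trans isomer, while C2 has no acidic hydrogen, keeps its R configuration and thereby controls C3.

Step 8
Reactants: 10 ethyl (2R,3R)-5-bromo-7-methoxy-2-Ar-2,3-dihydro-1-benzofuran-3-carboxylate (2,3-trans)
Product: 11 [(2R,3S)-5-bromo-7-methoxy-2-Ar-2,3-dihydro-1-benzofuran-3-yl]methanol (2,3-trans)
Conditions: LiBH4, THF, 0 °C to rt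
Reagents that add atoms: none
Why: Ester reduction with LiBH4 to the primary alcohol spares the aryl bromide and the aryl silyl ether and breaks no bond at a stereocentre (the C3 descriptor becomes S only through CIP priorities).

Step 9
Reactants: 11 [(2R,3S)-5-bromo-7-methoxy-2-Ar-2,3-dihydro-1-benzofuran-3-yl]methanol
Product: 12 (2R,3S)-5-bromo-3-(TBS-oxymethyl)-7-methoxy-2-Ar-2,3-dihydro-1-benzofuran (DHB–Br)
Conditions: TBSCl, imidazole, DMF, rt
Reagents that add atoms: tert-butyldimethylsilyl chloride, CC(C)(C)[Si](C)(C)Cl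
Why: Standard silylation of the primary alcohol ensures that no alkoxide competes in the later polyanion acylation and that both protecting groups can be removed together by fluoride.

Step 10
Reactants: 12 (2R,3S)-5-bromo-3-(TBS-oxymethyl)-7-methoxy-2-Ar-2,3-dihydro-1-benzofuran; 13 N-methoxy-N-methylprop-2-enamide
Product: 14 (E)-3-DHB-N-methoxy-N-methylprop-2-enamide
Conditions: Pd(OAc)2 (5 mol%), P(o-tol)3 (10 mol%), Et3N, DMF, 100 °C
Reagents that add atoms: none
Why: Mizoroki–Heck reaction of the unhindered aryl bromide with the acrylamide proceeds by syn insertion and syn β-hydride elimination to the E alkene and delivers the cinnamoyl carbons as an amide suited to single acylation.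

Step 11
Reactants: 15 prop-2-enyl 3-oxobutanoate (allyl acetoacetate); 16 N-methoxy-N-methylacetamide
Product: 17 prop-2-enyl 3,5-dioxohexanoate
Conditions: LiN(i-Pr)2 (LDA, 2.1 equiv), THF, −78 to −20 °C; then 16, −78 to −20 °C; aq. HCl
Reagents that add atoms: none
Why: Claisen-type acylation of the acetoacetate dianion at its terminal carbon by an N-methoxy-N-methylamide stops at the chelated adduct until work-up, and the low temperature is kept so that the allyl ester dianion does not undergo Carroll rearrangement.

Step 12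
Reactants: 17 prop-2-enyl 3,5-dioxohexanoate; 14 (E)-3-DHB-N-methoxy-N-methylprop-2-enamide
Product: 18 prop-2-enyl (E)-9-DHB-3,5,7-trioxonon-8-enoate
Conditions: 17 (1.5 equiv), LiN(i-Pr)2 (LDA, 4.6 equiv), THF, −78 to −20 °C; then 14, −78 to −30 °C; AcOH quench at −78 °C; crude product used directly
Reagents that add atoms: none
Why: Claisen-type acylation of the 3,5-dioxohexanoate trianion takes place at its terminal carbanion, the most basic and nucleophilic site, in a 1,2 sense on the amide carbonyl, and the chelated tetrahedral adduct persists until the acidic quench so that the triketo ester never meets the polyanion.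

Step 13
Reactants: 18 prop-2-enyl (E)-9-DHB-3,5,7-trioxonon-8-enoate
Product: 20 prop-2-enyl 2,4-dihydroxy-6-[(E)-2-DHB-ethenyl]benzoate, via cyclic aldol adduct 19 (not isolated)
Conditions: aq. K2CO3/KHCO3 (pH about 10), THF, rt, argon; then AcOH to pH 5
Reagents that add atoms: none
Why: At pH about 10 the polyketone is present as its enolates, and the C2 carbanion between the ester and the C3 ketone adds to the C7 ketone (intramolecular aldol) to give carbinol 19, which loses water by an E1cB pathway and tautomerises twice to the aromatic 2,4-dihydroxybenzoate. The closest known reaction type is the biomimetic base-mediated aldol aromatisation of 3,5,7-triketo esters to β-resorcylates, the laboratory counterpart of the stilbene-synthase fold. The six-membered carbocycle closes in a 6-(enolexo)-exo-trig mode with C2–C7 as the only new skeletal bond. No stereocentre is created, since the two sp3 centres of 19 disappear on aromatisation, and C2 and C3 of the dihydrobenzofuran carry no enolisable hydrogen and are not affected. The step needs chemoselectivity for this aldol over the C6-to-C1 Claisen closure, lactonisation to a 4-hydroxy-2-pyranone and oxa-Michael addition at C9: in water without magnesium or alkoxide the enolised ester terminus is a poor acyl acceptor, pyranone formation needs acidic or dehydrating conditions that are avoided, and the para oxygen of the dihydrobenzofuran makes C9 a weak Michael acceptor while the C7 ketone remains electrophilic.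

Step 14
Reactants: 20 prop-2-enyl 2,4-dihydroxy-6-[(E)-2-DHB-ethenyl]benzoate
Product: 22 5-[(E)-2-DHB-ethenyl]benzene-1,3-diol, via resorcylic acid 21 (not isolated)
Conditions: Pd(PPh3)4 (5 mol%), morpholine, THF, rt; aq. KHSO4 wash; then DMSO, 110 °C
Reagents that add atoms: none
Why: Tsuji–Trost deallylation (π-allyl formation on zerovalent palladium with morpholine as allyl acceptor) frees β-resorcylic acid 21, which on heating undergoes protodecarboxylation through ipso-protonation of the ring activated by its ortho and para hydroxyls, under neutral conditions that spare both silyl ethers.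

Step 15
Reactants: 22 5-[(E)-2-DHB-ethenyl]benzene-1,3-diol
Product: 23 gnetofuran A
Conditions: Bu4NF, AcOH, THF, 0 °C to rt
Reagents that add atoms: none
Why: Fluoride cleavage of the alkyl and aryl silyl ethers, buffered with acetic acid so that the liberated 4-hydroxyphenyl group is not ionised and cannot open the benzylic C2–O bond through a quinone methide, releases the target without touching either stereocentre.

**Compound list**

1 | vanillin (4-hydroxy-3-methoxybenzaldehyde) | COc1cc(C=O)ccc1O | starting material
2 | 3-methoxy-4-(TIPS-oxy)benzaldehyde | COc1cc(C=O)ccc1O[Si](C(C)C)(C(C)C)C(C)C | intermediate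
3 | [3-methoxy-4-(TIPS-oxy)phenyl]methanol | COc1cc(CO)ccc1O[Si](C(C)C)(C(C)C)C(C)C | intermediate
4 | 4-bromo-2-methoxyphenol | COc1cc(Br)ccc1O | starting material
5 | 4-bromo-2-iodo-6-methoxyphenol | COc1cc(Br)cc(I)c1O | intermediate
6 | 5-bromo-1-iodo-3-methoxy-2-(Ar-methoxy)benzene | COc1cc(Br)cc(I)c1OCc1ccc(O[Si](C(C)C)(C(C)C)C(C)C)c(OC)c1 | intermediate
7 | ethyl diazoacetate | CCOC(=O)C=[N+]=[N-] | starting material
8 | ethyl 2-[5-bromo-3-methoxy-2-(Ar-methoxy)phenyl]-2-diazoacetate | CCOC(=O)C(=[N+]=[N-])c1cc(Br)cc(OC)c1OCc1ccc(O[Si](C(C)C)(C(C)C)C(C)C)c(OC)c1 | intermediate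
9 | ethyl (2R,3S)-5-bromo-7-methoxy-2-Ar-2,3-dihydro-1-benzofuran-3-carboxylate (cis) | COc1cc([C@@H]2Oc3c(OC)cc(Br)cc3[C@@H]2C(=O)OCC)ccc1O[Si](C(C)C)(C(C)C)C(C)C | intermediate
10 | ethyl (2R,3R)-5-bromo-7-methoxy-2-Ar-2,3-dihydro-1-benzofuran-3-carboxylate (trans) | COc1cc([C@@H]2Oc3c(OC)cc(Br)cc3[C@H]2C(=O)OCC)ccc1O[Si](C(C)C)(C(C)C)C(C)C | intermediate
11 | [(2R,3S)-5-bromo-7-methoxy-2-Ar-2,3-dihydro-1-benzofuran-3-yl]methanol (trans) | COc1cc([C@@H]2Oc3c(OC)cc(Br)cc3[C@H]2CO)ccc1O[Si](C(C)C)(C(C)C)C(C)C | intermediate
12 | (2R,3S)-5-bromo-3-(TBS-oxymethyl)-7-methoxy-2-Ar-2,3-dihydro-1-benzofuran (DHB–Br) | COc1cc([C@@H]2Oc3c(OC)cc(Br)cc3[C@H]2CO[Si](C)(C)C(C)(C)C)ccc1O[Si](C(C)C)(C(C)C)C(C)C | intermediate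
13 | N-methoxy-N-methylprop-2-enamide | C=CC(=O)N(C)OC | starting material
14 | (E)-3-DHB-N-methoxy-N-methylprop-2-enamide | COc1cc([C@@H]2Oc3c(OC)cc(/C=C/C(=O)N(C)OC)cc3[C@H]2CO[Si](C)(C)C(C)(C)C)ccc1O[Si](C(C)C)(C(C)C)C(C)C | intermediate
15 | prop-2-enyl 3-oxobutanoate (allyl acetoacetate) | C=CCOC(=O)CC(C)=O | starting material
16 | N-methoxy-N-methylacetamide | CC(=O)N(C)OC | starting material
17 | prop-2-enyl 3,5-dioxohexanoate | C=CCOC(=O)CC(=O)CC(C)=O | intermediate
18 | prop-2-enyl (E)-9-DHB-3,5,7-trioxonon-8-enoate | COc1cc([C@@H]2Oc3c(OC)cc(/C=C/C(=O)CC(=O)CC(=O)CC(=O)OCC=C)cc3[C@H]2CO[Si](C)(C)C(C)(C)C)ccc1O[Si](C(C)C)(C(C)C)C(C)C | intermediate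
19 | prop-2-enyl 2-hydroxy-4,6-dioxo-2-[(E)-2-DHB-ethenyl]cyclohexane-1-carboxylate (cyclic aldol adduct of step 13, not isolated, ring centres undefined) | COc1cc([C@@H]2Oc3c(OC)cc(/C=C/C4(O)CC(=O)CC(=O)C4C(=O)OCC=C)cc3[C@H]2CO[Si](C)(C)C(C)(C)C)ccc1O[Si](C(C)C)(C(C)C)C(C)C | intermediate
20 | prop-2-enyl 2,4-dihydroxy-6-[(E)-2-DHB-ethenyl]benzoate | COc1cc([C@@H]2Oc3c(OC)cc(/C=C/c4cc(O)cc(O)c4C(=O)OCC=C)cc3[C@H]2CO[Si](C)(C)C(C)(C)C)ccc1O[Si](C(C)C)(C(C)C)C(C)C | intermediate
21 | 2,4-dihydroxy-6-[(E)-2-DHB-ethenyl]benzoic acid (formed in step 14, not isolated) | COc1cc([C@@H]2Oc3c(OC)cc(/C=C/c4cc(O)cc(O)c4C(=O)O)cc3[C@H]2CO[Si](C)(C)C(C)(C)C)ccc1O[Si](C(C)C)(C(C)C)C(C)C | intermediate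
22 | 5-[(E)-2-DHB-ethenyl]benzene-1,3-diol | COc1cc([C@@H]2Oc3c(OC)cc(/C=C/c4cc(O)cc(O)c4)cc3[C@H]2CO[Si](C)(C)C(C)(C)C)ccc1O[Si](C(C)C)(C(C)C)C(C)C | intermediate
23 | gnetofuran A, 5-[(E)-2-[(2R,3S)-2-(4-hydroxy-3-methoxyphenyl)-3-(hydroxymethyl)-7-methoxy-2,3-dihydro-1-benzofuran-5-yl]ethenyl]benzene-1,3-diol | COc1cc([C@@H]2Oc3c(OC)cc(/C=C/c4cc(O)cc(O)c4)cc3[C@H]2CO)ccc1O | target

**Step count**

Total steps: 15. Longest linear sequence: 13 steps (from vanillin: steps 1, 2, 4–10, 12–15).

**Steps most likely to fail**

1. Step 13 (key step). The polyketone may fold along a competing path: Claisen closure from C6 onto the ester carbon, lactonisation, or oxa-Michael addition. The aldol may also stall before dehydration. The fallback sets out from 18. Treatment with Pd(PPh3)4 and morpholine in THF at 0 °C removes the allyl group and gives (E)-9-DHB-3,5,7-trioxonon-8-enoic acid F1. As a carboxylate, its C1 terminus can act neither as acyl acceptor nor as lactone partner. In near-neutral aqueous phosphate buffer with THF, only the C2-to-C7 aldol remains open, and it should close to the resorcylic acid. That acid is 21, where the fallback rejoins the route at the heating stage of step 14.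

2. Step 12. The trianion may be quenched by proton transfer, may add in a conjugate sense to the unsaturated amide, or its allyl ester may undergo [3,3] rearrangement before acylation. The fallback sets out from 14 and moves the ester into a masked acylketene. Commercial 2,2,6-trimethyl-4H-1,3-dioxin-4-one is C-acetylated through its lithium dienolate (LiN(SiMe3)2, then acetyl chloride, THF, −78 °C) to give 2,2-dimethyl-6-(2-oxopropyl)-4H-1,3-dioxin-4-one F2. Its dilithium dienolate (LDA, 2 equiv, −78 °C) is acylated by 14 to give 6-[(E)-6-DHB-2,4-dioxohex-5-enyl]-2,2-dimethyl-4H-1,3-dioxin-4-one F3. Heating F3 in toluene at 110 °C with allyl alcohol should induce retro-[4+2] loss of acetone, and the acylketene is trapped by the alcohol. The product is 18, where the route resumes; no allyl ester polyanion is involved.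

3. Step 6. The catalyst may discriminate poorly between the two enantiotopic benzylic hydrogens, or a stepwise hydride-transfer pathway on the very electron-rich benzyl group may erode selectivity. Either would leave material of insufficient enantiomeric purity that recrystallisation of 10 or 11 cannot upgrade. The fallback sets out from 11 and takes the stereochemistry from resolution. Alcohol 11 is esterified with (S)-2-methoxy-2-phenylacetic acid (DCC, DMAP, CH2Cl2, 0 °C). This gives [(2R,3S)-5-bromo-7-methoxy-2-Ar-2,3-dihydro-1-benzofuran-3-yl]methyl (S)-2-methoxy-2-phenylacetate F4, together with its diastereomer from the minor enantiomer, the (2S,3R)-configured ester F5. The two are separated by chromatography or crystallisation. Reductive cleavage of F4 with LiBH4 in THF returns 11 as a single enantiomer, and the route continues with step 9.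

**Further compounds**

F1 | step 13 | (E)-9-DHB-3,5,7-trioxonon-8-enoic acid | COc1cc([C@@H]2Oc3c(OC)cc(/C=C/C(=O)CC(=O)CC(=O)CC(=O)O)cc3[C@H]2CO[Si](C)(C)C(C)(C)C)ccc1O[Si](C(C)C)(C(C)C)C(C)C
F2 | step 12 | 2,2-dimethyl-6-(2-oxopropyl)-4H-1,3-dioxin-4-one | CC(=O)CC1=CC(=O)OC(C)(C)O1
F3 | step 12 | 6-[(E)-6-DHB-2,4-dioxohex-5-enyl]-2,2-dimethyl-4H-1,3-dioxin-4-one | COc1cc([C@@H]2Oc3c(OC)cc(/C=C/C(=O)CC(=O)CC4=CC(=O)OC(C)(C)O4)cc3[C@H]2CO[Si](C)(C)C(C)(C)C)ccc1O[Si](C(C)C)(C(C)C)C(C)C
F4 | step 6 | [(2R,3S)-5-bromo-7-methoxy-2-Ar-2,3-dihydro-1-benzofuran-3-yl]methyl (S)-2-methoxy-2-phenylacetate | COc1cc([C@@H]2Oc3c(OC)cc(Br)cc3[C@H]2COC(=O)[C@@H](OC)c5ccccc5)ccc1O[Si](C(C)C)(C(C)C)C(C)C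
F5 | step 6 | [(2S,3R)-5-bromo-7-methoxy-2-Ar-2,3-dihydro-1-benzofuran-3-yl]methyl (S)-2-methoxy-2-phenylacetate | COc1cc([C@H]2Oc3c(OC)cc(Br)cc3[C@@H]2COC(=O)[C@@H](OC)c5ccccc5)ccc1O[Si](C(C)C)(C(C)C)C(C)C
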